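## The problem

Compound 29 is a hexacyclic resveratrol trimer in which a bicyclo[3.2.1]oct-2-ene-4,8-dione (six-membered ring A, C1-C2-C3-C4-C5-C8; five-membered ring B, C1-C8-C5-C6-C7) shares its quaternary bridgehead C1 and the enone carbon C2 with a cis-fused cyclopenta[a]indane (ring C, C1-C2-C9-C11-C12; ring D, C9-C10-aryl-aryl-C11; resorcinol ring E). C6 carries a 3,5-dihydroxyphenyl group and C7, C10 and C12 a 4-hydroxyphenyl group each. In what follows α is the face of ring C that carries H-9, H-11 and the C12 aryl group, and β the face on which ring D lies. There are eight stereocentres (C1, C5, C6, C7, C9, C10, C11, C12), and they can be made to control one another in a chain. C11, taken from the chiral pool, fixes C9 and C10 through ring D closure and then C12 by addition to the convex face. C12 fixes C7, a catalyst fixes C6, the epimerisable C5 settles trans to C6, and C5 finally delivers C8 to one face of C1. The fragile features are the seven phenols and three electron-rich dioxygenated rings (kept as methyl ethers to the end, but still able to capture cations and acylium ions), the doubly benzylic C10–H, and the unsaturated ketone around C2. The 1,3-diketone is also fragile: its central carbon C5 is a bridgehead, so it cannot hide as an enolate from retro-Claisen cleavage. The feature that invites the key step is the one-carbon ketone bridge C8, which ties C5 to the quaternary C1 across the seven-membered carbocycle C1–C7. A cyclohept-1-ene (C1=C2) carrying an acyl radical on C5 therefore closes rings A and B by forming only C8–C1, with no ionic intermediate for the arenes to intercept. In that ring C5 lies across from both alkene carbons, so attack at C1 and not at C2 has to be secured by the tethers.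

## Retrosynthesis

**Late functional group changes (29 back to 26).** The seven O–methyl bonds of 28 are cut last, and the C2=C3 unsaturation is removed to give diketone 26, from which it returns through silyl enol ether 27. This is preferred to carrying the enone through the ring closure, because in 26 the C4 ketone can enolise only toward C3 and the C8 ketone not at all, so the dehydrogenation has a single possible outcome.

**C8–C1 (26 back to 25).** Cutting the bond between the bridging carbonyl and the quaternary carbon opens rings A and B together and leaves the cycloheptenone phenyl selenoester 25. The neighbouring cuts C1–C7 and C1–C12 would each require an intermolecular or cationic quaternisation beside two aryl-bearing carbons. The chosen cut forms the quaternary centre intramolecularly, by a radical that the methoxyarenes tolerate, with its configuration dictated by C5. The forward reaction must close at C1 and not at C2, and must be faster than loss of CO.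

**C8–Se and C4–C5 (25 back to 22).** The selenoester comes from β-keto tert-butyl ester 23, and the seven-membered ring from diester 22 by cutting C4–C5 (Dieckmann). The cis C1=C2 bond already holds the two chains together. A tert-butyl ester at C8 and a methyl ester at C4 are chosen so that only the C5 enolate finds an acyl acceptor. The more acidic allylic C3 position would otherwise divert the closure.

**C2–C3 and C6–aryl (22 back to 16).** The acetate arm (C3, C4) is cut from enol triflate 20 and methyl bromoacetate 21. The C6 aryl group is cut from enoate 18 and boronic acid 19 under catalyst control. The enoate is obtained from the saturated ester 16 by dehydrogenation. Arylation is placed before the coupling so that the base-sensitive, doubly allylic H-7 of 18 survives for one step only.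

**C7–aryl, C1=C7 and C12–aryl (16 back to 8).** Both 4-methoxyphenyl groups come from 4-bromoanisole 9 by conjugate addition: the first to C12 of enone 8, the second to C7 of the exocyclic enone 14. Enone 14 is made from the first enolate and aldehyde 10 through aldol 12. Trapping the second enolate as triflate 16 fixes the tetrasubstituted C1=C2 bond without any regiochemical choice. This order (chain first, aryl second) is taken because attack anti to the C12 aryl group then gives the required C7 configuration, while the reverse order would give its epimer.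

**Ring D and the first two C–C bonds (8 back to 1, 2, 3).** The bond from ring E to C10 is cut (Friedel–Crafts), then C9–C10 (aldol) and C11–aryl (conjugate addition). This leaves the commercially available silyloxy enone 1, aryl bromide 2 and aldehyde 3, joined through aldol 5. Closing ring D on a simple cyclopentanone uses the nucleophilicity of the dimethoxyphenyl ring constructively, and sets C9 and C10 from C11.

## Roads not taken

**Alternative 1:** The cuts are C1–C7 and C1–C12. In the forward sense a chiral Brønsted acid would protonate the two stilbene arms of the acyclic triketone A1 at C6 and C11, and the enol at C1 would capture the two 4-methoxybenzylic cations in turn to give spirodione A2 with rings B and C. The merit is real: the quaternary carbon and two rings arise in one redox-neutral step from an acyclic precursor, without tin or selenium, and a working version would be clearly shorter than the chosen plan. The weak points are stereochemical and chemoselective. Five stereocentres (C1, C6, C7, C11, C12) would have to be set at once, by enantioselective protonation of two trisubstituted styrenes and two diastereoselective captures of long-lived cations. The second capture forms a quaternary carbon between two benzylic methines and competes with O-alkylation and with elimination back to the stilbene. A2 still lacks rings D and E. C9 is an unactivated methylene in A2, so the C9–C10 bond and the C10 stereocentre remain to be installed at a crowded site. The chosen plan is longer, but each centre is set by a reaction type of known stereochemical sense; that is what it sets against the convergence of A1 to A2.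

**Alternative 2:** The cut goes through three bonds of ring E. Cp*RuCl(cod) would join the ethoxyethynyl group at C10 and the ethynyl group at C11 of diyne A3 with ethoxyethyne A4, closing rings D and E together and giving the mixed ether A5. This end game is better than the chosen plan in one respect: the oxidation-prone resorcinol ring does not exist until the last C–C bond formation. In the chosen plan that ring is carried through twelve further steps. Ruthenium cyclotrimerisation of 1,6-diynes with a terminal alkyne is also reliable for the meta pattern needed. Its weakness is that it leaves the core problem unsolved. A3 must already contain the bicyclo[3.2.1]octenedione with its quaternary C1, and in addition three propargylic stereocentres (C9, C10, C11). Of these, C9 is γ to the enone carbonyl and epimerisable, and C10 carries an acid-sensitive ynol ether. The chosen plan uses the same aromatic ring as the nucleophile that closes ring D, which sets C9 and C10 from C11; A3 would have to set them independently.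

**Alternative 3:** The cut is C2–C9. The potassium enolate of the indanone in A6 would add to C2 of the β-methoxy enone (5-exo-trig) and expel methoxide, giving triketone A7 with ring C closed and the enone already in place. This is tin-free and saves the two-step dehydrogenation that the chosen plan needs after its key step. Two things weigh against it. First, A6 already contains the bicyclic diketone with the quaternary C1 bearing the C12 chain, so the hardest bond is moved upstream without a method for it, and the liberated methoxide can open the non-enolisable 1,3-diketone. Second, C10 is a ketone in A7. Aryl addition followed by ionic reduction would deliver hydride to the convex face and leave the aryl group on the concave face, the opposite of the target. The chosen plan sets C10 through the geometry of a Friedel–Crafts closure and makes C1 quaternary intramolecularly under the control of C5.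

Key step: step 11

Remark 1: the carbinol centres made in steps 1 and 3 (C10 of 5, C7 of 12) are not controlled and are drawn without configuration, since both epimers converge in steps 2 and 4; C5 of 17 is likewise undefined.

Remark 2: (S)-BINAP–rhodium is assumed to add the aryl group to the (E)-enoate of 18 on the same face as with simple (E)-crotonates, which corresponds to the C6 configuration drawn for 20; the enantiomeric ligand is the one to use if the facial sense is the opposite.

## Route

Step 1
Reactants: 1 (R)-4-(tert-butyldimethylsilyloxy)cyclopent-2-en-1-one; 2 1-bromo-3,5-dimethoxybenzene; 3 4-methoxybenzaldehyde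
Product: 5 aldol adduct 2-[hydroxy(4-methoxyphenyl)methyl]-3-(3,5-dimethoxyphenyl)-4-(tert-butyldimethylsilyloxy)cyclopentan-1-one (2,3-trans-3,4-trans), via bromomagnesium enolate 4 (not isolated)
Conditions: 2, Mg, THF; CuBr·SMe2 (10 mol%), 1, THF, −40 °C; then 3, −78 °C; aq NH4Cl
Reagents that add atoms: none
Why: Copper-catalysed 1,4-addition of the aryl Grignard reagent goes anti to the silyloxy group and so sets C11 from the chiral-pool centre; enolate 4 exists only toward C9 and is trapped there by aldehyde 3 (three-component conjugate addition–aldol coupling), the C9 chain ending trans to the C11 aryl group.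

Step 2
Reactants: 5 aldol adduct
Product: 8 tricyclic enone (rings C/D/E closed; C2 ketone; C1=C12), via (E)-benzylidene ketone 6 (not isolated), via tricyclic silyloxy ketone 7 (not isolated)
Conditions: BF3·OEt2, CH2Cl2, −40 → 0 °C; then DBU (excess), 0 °C → rt
Reagents that add atoms: none
Why: BF3 ionises the 4-methoxybenzylic carbinol and H-9 is lost to give 6; its BF3-bound enone is attacked at C10 from the β face by the ortho carbon of the dimethoxyphenyl ring (intramolecular Friedel–Crafts conjugate alkylation), closing ring D with H-9 and H-11 necessarily cis and, because the aryl group of the (E)-alkene lies on the C11 side, with the C10 aryl group exo; DBU then expels silanolate from C12 of 7 (E1cB), after ring D has locked C11.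

Step 3
Reactants: 8 tricyclic enone; 9 4-bromoanisole; 10 tert-butyl 4-oxobutanoate
Product: 12 aldol adduct (C12 4-methoxyphenyl α; C1 bears CH(OH)CH2CH2CO2t-Bu), via bromomagnesium enolate 11 (not isolated)
Conditions: 9, Mg, THF; CuBr·SMe2 (10 mol%), 8, THF, −40 °C; then 10, −78 °C; aq NH4Cl
Reagents that add atoms: none
Why: Copper-catalysed conjugate arylation of the bicyclic enone occurs on the convex α face, anti to ring E at C11, and sets C12; enolate 11 is formed only toward C1 and adds to aldehyde 10 (aldol), the tert-butyl ester resisting lactonisation.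

Step 4
Reactants: 12 aldol adduct
Product: 14 (E)-alkylidene ketone (exocyclic C1=C7; chain syn to C12), via methanesulfonate 13 (not isolated)
Conditions: MsCl, Et3N, CH2Cl2, 0 °C → rt
Reagents that add atoms: none
Why: Mesylation and E1cB elimination give the more stable (E)-2-alkylidene ketone and erase the uncontrolled C1 and C7 centres; Et3N is the only base so that the exocyclic double bond does not migrate to C1=C12.

Step 5
Reactants: 14 (E)-alkylidene ketone; 9 4-bromoanisole
Product: 16 enol triflate (C2–OTf; C1=C2; C7 stereocentre), via bromomagnesium enolate 15 (not isolated)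
Conditions: 9, Mg, THF; CuBr·SMe2 (10 mol%), 14, THF, −40 °C; then N-(5-chloro-2-pyridyl)triflimide, −78 °C → rt
Reagents that add atoms: N-(5-chloro-2-pyridyl)bis(trifluoromethanesulfonimide), FC(F)(F)S(=O)(=O)N(c1ccc(Cl)cn1)S(=O)(=O)C(F)(F)F
Why: In this conjugate addition–enolate triflation the aryl group should enter C7 from the β face, anti to the α aryl group on the adjacent C12, which with the (E)-alkene gives the required C7 configuration; enolate 15 can only be C2(O)=C1, so O-sulfonylation fixes the tetrasubstituted C1=C2 bond without a regiochemical choice.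

Step 6
Reactants: 16 enol triflate
Product: 18 (E)-enoate (C5=C6), via α-phenylselanyl ester 17 (not isolated)
Conditions: LDA (LiN(i-Pr)2), THF, −78 °C; PhSeBr; then 30% H2O2, pyridine, CH2Cl2, 0 °C → rt
Reagents that add atoms: none
Why: The tert-butyl ester is the only enolisable carbonyl, so selenenylation occurs at C5, and oxidation at selenium with syn-elimination toward C6 gives the (E)-enoate (selenoxide elimination); the enol triflate and the aryl ethers are inert to both stages.

Step 7
Reactants: 18 (E)-enoate; 19 3,5-dimethoxyphenylboronic acid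
Product: 20 enol triflate with C6 3,5-dimethoxyphenyl group
Conditions: [Rh(OH)(cod)]2 (3 mol%), (S)-BINAP (7 mol%), 19 (3 equiv), dioxane–H2O 10:1, 50 °C
Reagents that add atoms: none
Why: Rhodium-catalysed asymmetric 1,4-addition of an arylboronic acid to an (E)-enoate (Hayashi–Miyaura reaction) sets C6 under catalyst control (Remark 2); base-free conditions spare the doubly allylic H-7, and the enol triflate is not touched by monovalent rhodium.

Step 8
Reactants: 20 enol triflate; 21 methyl bromoacetate
Product: 22 diester (C2–CH2CO2Me; C5H2–CO2t-Bu)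
Conditions: 21, Zn, THF; then 20, Pd2(dba)3 (2.5 mol%), XPhos (10 mol%), THF, 60 °C
Reagents that add atoms: none
Why: Negishi coupling of the Reformatsky reagent with the hindered enol triflate gives the β,γ-unsaturated methyl ester and introduces C3 and C4 at the oxidation level needed for ring closure.

Step 9
Reactants: 22 diester
Product: 23 cycloheptenone β-keto tert-butyl ester (C4 ketone; C5–CO2t-Bu; C5/C6/C7 all-trans)
Conditions: KOt-Bu (2.2 equiv), THF (0.01 M), 0 °C → rt; aq NH4Cl
Reagents that add atoms: none
Why: Dieckmann condensation closes the seven-membered ring; only attack of the C5 enolate on the C4 methyl ester is productive because the tert-butyl ester is no acyl acceptor for the more acidic C3 enolate, the product leaves the equilibrium as its enolate, and C5 is set on protonation as the more stable epimer trans to the C6 aryl group.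

Step 10
Reactants: 23 β-keto tert-butyl ester
Product: 25 cycloheptenone β-keto phenyl selenoester, via β-keto acid 24 (not isolated)
Conditions: TFA, CH2Cl2, 0 °C; evaporate at 0 °C; then PhSeSePh, Bu3P, CH2Cl2, 0 °C
Reagents that add atoms: diphenyl diselenide, c1ccc(cc1)[Se][Se]c1ccccc1
Why: Acidolysis of the tert-butyl ester gives acid 24, which is kept cold to prevent decarboxylation and converted at once to the selenoester by phosphine–diselenide activation; C5 remains the thermodynamic all-trans epimer.

Step 11
Reactants: 25 cycloheptenone β-keto phenyl selenoester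
Product: 26 bicyclo[3.2.1]octane-4,8-dione (2,3-dihydro derivative of 28; H-2 α)
Conditions: Bu3SnH (1.3 equiv, syringe pump), Et3B (0.3 equiv), air (trace), toluene (0.005 M), −20 °C → rt
Reagents that add atoms: none
Why: Et3B and oxygen start a tin hydride chain in which the stannyl radical removes the phenylselanyl group from the keto tautomer of 25; the acyl radical at C8 adds across the seven-membered ring to C1 of the tetrasubstituted C1=C2 bond, and the tertiary C2 radical takes hydrogen from Bu3SnH. The closest known reaction type is the Bu3SnH-mediated cyclisation of acyl radicals from phenyl selenoesters onto alkenes, run here in the transannular mode. Ring B (C1, C8, C5, C6, C7) closes 5-exo-trig through the sp3 tether C5–C6–C7, and the same bond completes ring A (C1, C2, C3, C4, C5, C8), formally a 6-endo-trig closure through C5–C4–C3. C8 starts equidistant from C1 and C2, so the regioselectivity comes from the tethers: attack at C2 would be a 5-exo closure through the trigonal C4 ketone to a bridged cyclopentane-1,3-dione and is disfavoured, while the aryl-substituted sp3 tether favours 5-exo attack at C1. The new quaternary centre C1 is set by C5: in the all-trans C5/C6/C7 array C8 can reach the alkene only on the α face, opposite ring D. At C2 hydrogen should be delivered axially from the α face, flanked only by H-9 and the two carbonyl carbons, giving the trans A/C fusion drawn; this centre is removed in step 13, so its epimer would serve equally. Cyclisation must outrun loss of CO (which would give a ketone-stabilised C5 radical) and direct reduction, which low temperature, high dilution and slow addition of the stannane are meant to secure.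

Step 12
Reactants: 26 bicyclic diketone
Product: 27 C3=C4 trimethylsilyl enol ether
Conditions: TMSOTf, Et3N, CH2Cl2, 0 °C
Reagents that add atoms: trimethylsilyl trifluoromethanesulfonate, C[Si](C)(C)OS(=O)(=O)C(F)(F)F
Why: Soft enolisation and silylation; the C4 ketone can enolise only toward C3 because C5 is a bridgehead, and the C8 ketone has no enolisable α-hydrogen, so a single silyl enol ether forms.

Step 13
Reactants: 27 silyl enol ether
Product: 28 heptamethyl ether of the target (C2=C3 enone)
Conditions: Pd(OAc)2 (1.1 equiv), MeCN, rt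
Reagents that add atoms: none
Why: Saegusa–Ito oxidation; after transfer of C3 to palladium, β-hydride elimination can only take H-2, which gives the C2=C3 enone and removes the C2 stereocentre.

Step 14
Reactants: 28 heptamethyl ether
Product: 29 target CNP0407321.1
Conditions: BBr3 (14 equiv), CH2Cl2, −78 °C → rt; then H2O, 0 °C
Reagents that add atoms: none
Why: Lewis acid cleavage of all seven aryl methyl ethers; the conditions are non-nucleophilic toward the bridged 1,3-diketone, and no stereocentre can epimerise to a more stable arrangement (C9 is held cis by ring D).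

## Compound list

1 | (R)-4-(tert-butyldimethylsilyloxy)cyclopent-2-en-1-one | O=C1C=C[C@H](O[Si](C)(C)C(C)(C)C)C1 | starting material
2 | 1-bromo-3,5-dimethoxybenzene | COc1cc(Br)cc(OC)c1 | starting material
3 | 4-methoxybenzaldehyde | COc1ccc(C=O)cc1 | starting material
4 | bromomagnesium C2(O)=C9 enolate of the 1,4-adduct (C11 aryl β, C12 silyloxy α; not isolated) | Br[Mg]OC1=C[C@@H](c2cc(OC)cc(OC)c2)[C@H](O[Si](C)(C)C(C)(C)C)C1 | intermediate
5 | 2-[hydroxy(4-methoxyphenyl)methyl]-3-(3,5-dimethoxyphenyl)-4-(tert-butyldimethylsilyloxy)cyclopentan-1-one, 2,3-trans-3,4-trans, carbinol centre undefined | O=C1C[C@@H](O[Si](C)(C)C(C)(C)C)[C@H](c2cc(OC)cc(OC)c2)[C@H]1C(O)c1ccc(OC)cc1 | intermediate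
6 | (E)-2-(4-methoxybenzylidene)-3-(3,5-dimethoxyphenyl)-4-(tert-butyldimethylsilyloxy)cyclopentan-1-one, 3,4-trans (not isolated) | O=C1C[C@@H](O[Si](C)(C)C(C)(C)C)[C@H](c2cc(OC)cc(OC)c2)/C1=C\c1ccc(OC)cc1 | intermediate
7 | tricyclic C2 ketone with rings C, D, E closed: H-9 and H-11 α (cis fusion), C10 4-methoxyphenyl α (exo), C12 silyloxy α (not isolated) | O=C1[C@H]3[C@H](c4ccc(OC)cc4)c4c(OC)cc(OC)cc4[C@H]3[C@H](O[Si](C)(C)C(C)(C)C)C1 | intermediate
8 | tricyclic enone: C2 ketone, C1=C12, H-9 and H-11 cis, C10 4-methoxyphenyl exo | O=C1[C@H]3[C@H](c4ccc(OC)cc4)c4c(OC)cc(OC)cc4[C@H]3C=C1 | intermediate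
9 | 4-bromoanisole | COc1ccc(Br)cc1 | starting material
10 | tert-butyl 4-oxobutanoate | CC(C)(C)OC(=O)CCC=O | starting material
11 | bromomagnesium C2(O)=C1 enolate with C12 4-methoxyphenyl α (not isolated) | Br[Mg]OC=1[C@H]3[C@H](c4ccc(OC)cc4)c4c(OC)cc(OC)cc4[C@H]3[C@H](c3ccc(OC)cc3)C=1 | intermediate
12 | aldol adduct: C12 4-methoxyphenyl α, C1 chain CH(OH)CH2CH2CO2t-Bu β, carbinol centre undefined | O=C1[C@H]3[C@H](c4ccc(OC)cc4)c4c(OC)cc(OC)cc4[C@H]3[C@H](c3ccc(OC)cc3)[C@H]1C(O)CCC(=O)OC(C)(C)C | intermediate
13 | C7 methanesulfonate of 12 (not isolated) | O=C1[C@H]3[C@H](c4ccc(OC)cc4)c4c(OC)cc(OC)cc4[C@H]3[C@H](c3ccc(OC)cc3)[C@H]1C(OS(C)(=O)=O)CCC(=O)OC(C)(C)C | intermediate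
14 | (E)-alkylidene ketone: exocyclic C1=C7, CH2CH2CO2t-Bu chain syn to C12 | O=C1[C@H]3[C@H](c4ccc(OC)cc4)c4c(OC)cc(OC)cc4[C@H]3[C@H](c3ccc(OC)cc3)/C1=C\CCC(=O)OC(C)(C)C | intermediate
15 | bromomagnesium C2(O)=C1 enolate carrying the C7 stereocentre (not isolated) | Br[Mg]OC=1[C@H]3[C@H](c4ccc(OC)cc4)c4c(OC)cc(OC)cc4[C@H]3[C@H](c3ccc(OC)cc3)C=1[C@H](c1ccc(OC)cc1)CCC(=O)OC(C)(C)C | intermediate
16 | enol triflate: C2–OTf, C1=C2, C7(H)(4-methoxyphenyl)CH2CH2CO2t-Bu | FC(F)(F)S(=O)(=O)OC=1[C@H]3[C@H](c4ccc(OC)cc4)c4c(OC)cc(OC)cc4[C@H]3[C@H](c3ccc(OC)cc3)C=1[C@H](c1ccc(OC)cc1)CCC(=O)OC(C)(C)C | intermediate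
17 | C5 phenylselanyl derivative of 16, C5 undefined (not isolated) | FC(F)(F)S(=O)(=O)OC=1[C@H]3[C@H](c4ccc(OC)cc4)c4c(OC)cc(OC)cc4[C@H]3[C@H](c3ccc(OC)cc3)C=1[C@H](c1ccc(OC)cc1)CC([Se]c1ccccc1)C(=O)OC(C)(C)C | intermediate
18 | (E)-enoate: as 16 with C5=C6 | FC(F)(F)S(=O)(=O)OC=1[C@H]3[C@H](c4ccc(OC)cc4)c4c(OC)cc(OC)cc4[C@H]3[C@H](c3ccc(OC)cc3)C=1[C@H](c1ccc(OC)cc1)/C=C/C(=O)OC(C)(C)C | intermediate
19 | 3,5-dimethoxyphenylboronic acid | COc1cc(OC)cc(B(O)O)c1 | starting material
20 | enol triflate with C6 3,5-dimethoxyphenyl and C5H2CO2t-Bu | FC(F)(F)S(=O)(=O)OC=1[C@H]3[C@H](c4ccc(OC)cc4)c4c(OC)cc(OC)cc4[C@H]3[C@H](c3ccc(OC)cc3)C=1[C@H](c1ccc(OC)cc1)[C@@H](c1cc(OC)cc(OC)c1)CC(=O)OC(C)(C)C | intermediate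
21 | methyl bromoacetate | COC(=O)CBr | starting material
22 | diester: C2–CH2CO2Me (C3, C4) and C5H2–CO2t-Bu (C8) | COC(=O)CC=1[C@H]3[C@H](c4ccc(OC)cc4)c4c(OC)cc(OC)cc4[C@H]3[C@H](c3ccc(OC)cc3)C=1[C@H](c1ccc(OC)cc1)[C@@H](c1cc(OC)cc(OC)c1)CC(=O)OC(C)(C)C | intermediate
23 | cycloheptenone β-keto tert-butyl ester fused to rings C, D, E (C4 ketone, C5 ester, C5/C6/C7 all-trans) | O=C1CC=2[C@H]3[C@H](c4ccc(OC)cc4)c4c(OC)cc(OC)cc4[C@H]3[C@H](c3ccc(OC)cc3)C2[C@H](c3ccc(OC)cc3)[C@@H](c3cc(OC)cc(OC)c3)[C@@H]1C(=O)OC(C)(C)C | intermediate
24 | β-keto acid corresponding to 23 (not isolated) | O=C1CC=2[C@H]3[C@H](c4ccc(OC)cc4)c4c(OC)cc(OC)cc4[C@H]3[C@H](c3ccc(OC)cc3)C2[C@H](c3ccc(OC)cc3)[C@@H](c3cc(OC)cc(OC)c3)[C@@H]1C(=O)O | intermediate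
25 | cycloheptenone β-keto phenyl selenoester (key-step precursor) | O=C1CC=2[C@H]3[C@H](c4ccc(OC)cc4)c4c(OC)cc(OC)cc4[C@H]3[C@H](c3ccc(OC)cc3)C2[C@H](c3ccc(OC)cc3)[C@@H](c3cc(OC)cc(OC)c3)[C@@H]1C(=O)[Se]c1ccccc1 | intermediate
26 | 2,3-dihydro derivative of 28 (bicyclo[3.2.1]octane-4,8-dione, H-2 α) | O=C1C[C@H]2[C@H]3[C@H](c4ccc(OC)cc4)c4c(OC)cc(OC)cc4[C@H]3[C@H](c3ccc(OC)cc3)[C@]23C(=O)[C@H]1[C@H](c1cc(OC)cc(OC)c1)[C@H]3c1ccc(OC)cc1 | intermediate
27 | C3=C4 trimethylsilyl enol ether of 26 | C[Si](C)(C)OC1=C[C@H]2[C@H]3[C@H](c4ccc(OC)cc4)c4c(OC)cc(OC)cc4[C@H]3[C@H](c3ccc(OC)cc3)[C@]23C(=O)[C@H]1[C@H](c1cc(OC)cc(OC)c1)[C@H]3c1ccc(OC)cc1 | intermediate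
28 | heptamethyl ether of the target | O=C1C=C2[C@H]3[C@H](c4ccc(OC)cc4)c4c(OC)cc(OC)cc4[C@H]3[C@H](c3ccc(OC)cc3)[C@]23C(=O)[C@H]1[C@H](c1cc(OC)cc(OC)c1)[C@H]3c1ccc(OC)cc1 | intermediate
29 | CNP0407321.1 | O=C1C=C2[C@H]3[C@H](c4ccc(O)cc4)c4c(O)cc(O)cc4[C@H]3[C@H](c3ccc(O)cc3)[C@]23C(=O)[C@H]1[C@H](c1cc(O)cc(O)c1)[C@H]3c1ccc(O)cc1 | target

## Step count and least certain steps

Total step count: 14. Longest linear sequence: 14 steps (from 1).

**Step 11 (key step).** The most likely failures are loss of CO from the acyl radical before ring closure, closure at C2 instead of C1, and reduction of the non-cyclisable enol tautomer of 25. The fallback sets out from 23 and rejoins at 26. NaBH4 in MeOH at 0 °C reduces the C4 ketone to the β-hydroxy tert-butyl ester F1 (C4 epimers, both usable). TFA in CH2Cl2 gives the β-hydroxy acid F2, which cannot decarboxylate. PhSeSePh and Bu3P give the β-hydroxy phenyl selenoester F3. Bu3SnH and AIBN in benzene at 80 °C then form C8–C1 from an acyl radical that has neither an enol form nor a stabilised decarbonylation product, giving the hydroxy ketone F4. Dess–Martin periodinane oxidises F4 to 26. The price is two more steps and the loss of the regiochemical bias that the trigonal C4 provides.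

**Step 9.** Proton transfer to the more acidic allylic C3 position may stall the Dieckmann closure or divert it to intermolecular condensation and double-bond migration. The fallback sets out from 20 and rejoins at 23, and generates the C5 nucleophile from a C–Br bond instead of by deprotonation. Stille coupling of 20 with (Z)-1-ethoxy-2-(tributylstannyl)ethene (Pd(PPh3)4, LiCl, THF, 65 °C) gives the dienyl enol ether F5. LDA then CBr4 at −78 °C brominates C5, the only enolisable position, to the α-bromo ester F6. Mild aqueous acid (PPTS, acetone–H2O) unmasks the C4 aldehyde F7. SmI2 in THF at −78 °C closes C4–C5 by intramolecular Reformatsky reaction to the β-hydroxy ester F8. Dess–Martin periodinane then gives 23.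

**Step 10.** Decarboxylation of the free β-keto acid, or acid-induced migration of the C1=C2 bond, may occur before acyl transfer. The fallback sets out from 23 and rejoins at 25 without a free acid: 23 is heated with PhSeH in toluene at 110 °C, so that loss of tert-butanol gives the α-oxoketene, which the selenol captures at C8. This is the acylketene exchange by which tert-butyl β-keto esters are converted into β-keto thioesters, and it makes no new isolable compound.

**Step 5.** Facial selectivity at the exocyclic C7 may be poor, and O-sulfonylation of the hindered enolate incomplete. The fallback sets out from 14 and rejoins at 16 under reagent control. Rhodium-catalysed addition of 4-methoxyphenylboronic acid to 14 is run with [RhCl(C2H4)2]2 and the enantiomer of 2,5-diphenylbicyclo[2.2.2]octa-2,5-diene that directs the aryl group to the β face (KOH cat., dioxane–H2O, 30 °C). It gives the saturated ketone F9. Tf2O with 2,6-di-tert-butyl-4-methylpyridine in CH2Cl2 then forms the thermodynamic enol triflate 16. The C1=C2 enol is preferred over C2=C9, which would place a double bond at the ring fusion of the cis-fused bicycle.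

## Further compounds

F1 | step 11 | β-hydroxy tert-butyl ester (C4 carbinol of 23, C4 undefined) | OC1CC=2[C@H]3[C@H](c4ccc(OC)cc4)c4c(OC)cc(OC)cc4[C@H]3[C@H](c3ccc(OC)cc3)C2[C@H](c3ccc(OC)cc3)[C@@H](c3cc(OC)cc(OC)c3)[C@@H]1C(=O)OC(C)(C)C
F2 | step 11 | β-hydroxy acid (C4 undefined) | OC1CC=2[C@H]3[C@H](c4ccc(OC)cc4)c4c(OC)cc(OC)cc4[C@H]3[C@H](c3ccc(OC)cc3)C2[C@H](c3ccc(OC)cc3)[C@@H](c3cc(OC)cc(OC)c3)[C@@H]1C(=O)O
F3 | step 11 | β-hydroxy phenyl selenoester (C4 undefined) | OC1CC=2[C@H]3[C@H](c4ccc(OC)cc4)c4c(OC)cc(OC)cc4[C@H]3[C@H](c3ccc(OC)cc3)C2[C@H](c3ccc(OC)cc3)[C@@H](c3cc(OC)cc(OC)c3)[C@@H]1C(=O)[Se]c1ccccc1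
F4 | step 11 | C4 carbinol of 26 (C4 undefined) | OC1C[C@H]2[C@H]3[C@H](c4ccc(OC)cc4)c4c(OC)cc(OC)cc4[C@H]3[C@H](c3ccc(OC)cc3)[C@]23C(=O)[C@H]1[C@H](c1cc(OC)cc(OC)c1)[C@H]3c1ccc(OC)cc1
F5 | step 9 | C2 (Z)-2-ethoxyvinyl compound from 20 | CCO/C=C\C=1[C@H]3[C@H](c4ccc(OC)cc4)c4c(OC)cc(OC)cc4[C@H]3[C@H](c3ccc(OC)cc3)C=1[C@H](c1ccc(OC)cc1)[C@@H](c1cc(OC)cc(OC)c1)CC(=O)OC(C)(C)C
F6 | step 9 | C5 bromo ester of F5 (C5 undefined) | CCO/C=C\C=1[C@H]3[C@H](c4ccc(OC)cc4)c4c(OC)cc(OC)cc4[C@H]3[C@H](c3ccc(OC)cc3)C=1[C@H](c1ccc(OC)cc1)[C@@H](c1cc(OC)cc(OC)c1)C(Br)C(=O)OC(C)(C)C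
F7 | step 9 | C4 aldehyde with C5 bromo ester (C5 undefined) | O=CCC=1[C@H]3[C@H](c4ccc(OC)cc4)c4c(OC)cc(OC)cc4[C@H]3[C@H](c3ccc(OC)cc3)C=1[C@H](c1ccc(OC)cc1)[C@@H](c1cc(OC)cc(OC)c1)C(Br)C(=O)OC(C)(C)C
F8 | step 9 | β-hydroxy tert-butyl ester of the seven-membered ring (C4 undefined) | OC1CC=2[C@H]3[C@H](c4ccc(OC)cc4)c4c(OC)cc(OC)cc4[C@H]3[C@H](c3ccc(OC)cc3)C2[C@H](c3ccc(OC)cc3)[C@@H](c3cc(OC)cc(OC)c3)[C@@H]1C(=O)OC(C)(C)C
F0 | step 10 | none | none
F9 | step 5 | saturated C2 ketone with C7 4-methoxyphenyl (C1 chain β, H-1 α) | O=C1[C@H]3[C@H](c4ccc(OC)cc4)c4c(OC)cc(OC)cc4[C@H]3[C@H](c3ccc(OC)cc3)[C@H]1[C@H](c1ccc(OC)cc1)CCC(=O)OC(C)(C)C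
A1 | alternative 1 | acyclic 2,4,6-triketone with the C6=C7 and C11=C12 stilbene arms | CC(=O)C(C(=O)CC(=O)CC(=Cc1ccc(OC)cc1)c1cc(OC)cc(OC)c1)C(=Cc1ccc(OC)cc1)c1cc(OC)cc(OC)c1
A2 | alternative 1 | C5-acetyl spiro[4.4]nonane-1,6-dione with rings B and C | O=C2C[C@@H](c3cc(OC)cc(OC)c3)[C@H](c3ccc(OC)cc3)[C@]23C(=O)[C@H](C(C)=O)[C@H](c1cc(OC)cc(OC)c1)[C@H]3c1ccc(OC)cc1
A3 | alternative 2 | ring C diyne (C10 ethoxyethynyl, C11 ethynyl) on the bicyclic enedione core | O=C1C=C2[C@@H]([C@H](c4ccc(OC)cc4)C#COCC)[C@@H](C#C)[C@H](c3ccc(OC)cc3)[C@]23C(=O)[C@H]1[C@H](c1cc(OC)cc(OC)c1)[C@H]3c1ccc(OC)cc1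
A4 | alternative 2 | ethoxyethyne | C#COCC
A5 | alternative 2 | pentamethyl diethyl ether of the target | O=C1C=C2[C@H]3[C@H](c4ccc(OC)cc4)c4c(OCC)cc(OCC)cc4[C@H]3[C@H](c3ccc(OC)cc3)[C@]23C(=O)[C@H]1[C@H](c1cc(OC)cc(OC)c1)[C@H]3c1ccc(OC)cc1
A6 | alternative 3 | bicyclic β-methoxy enone carrying the 5,7-dimethoxy-1-oxoindan-3-yl group on C12 | O=C1C=C(OC)[C@]3([C@@H](c4ccc(OC)cc4)[C@H]4CC(=O)c5c(OC)cc(OC)cc45)C(=O)[C@H]1[C@H](c1cc(OC)cc(OC)c1)[C@H]3c1ccc(OC)cc1
A7 | alternative 3 | hexacyclic triketone with C10 carbonyl | O=C1C=C2[C@H]3C(=O)c4c(OC)cc(OC)cc4[C@H]3[C@H](c3ccc(OC)cc3)[C@]23C(=O)[C@H]1[C@H](c1cc(OC)cc(OC)c1)[C@H]3c1ccc(OC)cc1
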